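**Plan** (flavanone numbering: ring C = O1, C2, C3, C4; ring A = C4a to C8a; ring B primed)

- Retrosynthetic cuts, in order: the five MOM acetals; O1–C8a (aryl ether of ring C), giving an open-chain C2-silyloxy ketone with fluorine on C8a; C4–C4a (aryl ketone), giving a Weinreb amide and a ring A aryllithium; C2–C3 (aldol), giving the ring B aldehyde and a glycolate imide; C3′–geranyl and C6–prenyl (allylation of lithiated resorcinol bis-MOM ethers).
- Forward: each resorcinol receives its terpenyl chain between its two oxygens, ring B is formylated, C2–C3 is made by aldol, ring A is joined at C4, ring C is closed last, and the acetals are then removed.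
- Enabling feature: in the open chain the C4 carbonyl sits on C4a, ortho to C8a, so a fluorine on C8a is activated. O1 on C2 is tied to C8a through C2–C3–C4–C4a and can displace it in a 6-exo closure. The C5 and C7 oxygens are meta to C8a and C8 bears only H, so placing F on C8a fixes the 6-prenyl pattern.
- Stereochemistry: C2 and C3 are both set in one magnesium-catalysed Evans anti-aldol with the (S)-benzyloxazolidinone; no later step makes or breaks a bond at either centre.

Key step: step 11

Abbreviations: MOM = methoxymethyl; geranyl = (2E)-3,7-dimethylocta-2,6-dien-1-yl; prenyl = 3-methylbut-2-en-1-yl; TES = triethylsilyl; TMS = trimethylsilyl.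
Assumption: the fluororesorcinol of step 4 and the acetal acid of step 6 are taken as purchasable building blocks.

Step 1
Reactants: 1 resorcinol
Product: 2 1,3-bis(methoxymethoxy)benzene
Conditions: NaH, MOMCl, DMF, 0 °C → rt
Reagents that add atoms: chloromethyl methyl ether, COCCl
Why: Double Williamson O-alkylation of the bis-phenoxide should give the bis-MOM ether, whose acetal oxygens later direct lithiation.

Step 2
Reactants: 2 1,3-bis(methoxymethoxy)benzene; 3 geranyl bromide
Product: 5 2-geranyl-1,3-bis(methoxymethoxy)benzene, via aryllithium 4 (not isolated)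
Conditions: n-BuLi, THF, 0 °C; CuBr·SMe2 (10 mol%), 3, −78 °C → rt
Reagents that add atoms: none
Why: Directed ortho-metalation should occur at C2 between the two OMOM groups, and copper-catalysed SN2 allylic substitution on the primary bromide should attach the chain without allylic transposition or loss of the E geometry.

Step 3
Reactants: 5 2-geranyl-1,3-bis(methoxymethoxy)benzene
Product: 8 3-geranyl-2,4-bis(methoxymethoxy)benzaldehyde, via aryllithium 6 (not isolated), via lithium aminoalkoxide 7 (not isolated)
Conditions: n-BuLi, TMEDA, THF, −78 → 0 °C; DMF, −78 °C → rt; H2O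
Reagents that add atoms: N,N-dimethylformamide, CN(C)C=O
Why: A second directed ortho-metalation should take the only remaining position ortho to an OMOM group, and the aryllithium is formylated with DMF (Bouveault formylation), the hemiaminal alkoxide collapsing on aqueous quench.

Step 4
Reactants: 9 5-fluororesorcinol
Product: 10 1-fluoro-3,5-bis(methoxymethoxy)benzene
Conditions: NaH, MOMCl, DMF, 0 °C → rt
Reagents that add atoms: chloromethyl methyl ether, COCCl
Why: Double Williamson O-alkylation as in step 1 should leave the C–F bond untouched.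

Step 5
Reactants: 10 1-fluoro-3,5-bis(methoxymethoxy)benzene; 11 prenyl bromide
Product: 13 5-fluoro-1,3-bis(methoxymethoxy)-2-prenylbenzene, via aryllithium 12 (not isolated)
Conditions: n-BuLi, THF, −20 °C; CuBr·SMe2 (10 mol%), 11, −78 °C → rt
Reagents that add atoms: none
Why: Directed ortho-metalation should again select the carbon between the two coordinating OMOM groups (para to fluorine, so no aryne can form), and copper-catalysed allylation places the future C6 prenyl group.

Step 6
Reactants: 14 (4S)-4-benzyl-1,3-oxazolidin-2-one; 15 (methoxymethoxy)acetic acid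
Product: 17 (4S)-4-benzyl-3-[(methoxymethoxy)acetyl]-1,3-oxazolidin-2-one, via mixed pivalic anhydride 16 (not isolated)
Conditions: PivCl, Et3N, THF, −20 °C; then 14, LiCl, −20 °C → rt
Reagents that add atoms: none
Why: N-acylation of the oxazolidinone by the mixed pivalic anhydride under LiCl/Et3N activation is the standard entry to Evans imides.

Step 7
Reactants: 8 3-geranyl-2,4-bis(methoxymethoxy)benzaldehyde; 17 (4S)-4-benzyl-3-[(methoxymethoxy)acetyl]-1,3-oxazolidin-2-one
Product: 19 (4S)-4-benzyl-3-{(2R,3R)-3-[3-geranyl-2,4-bis(methoxymethoxy)phenyl]-3-hydroxy-2-(methoxymethoxy)propanoyl}-1,3-oxazolidin-2-one, via trimethylsilyl ether 18 (not isolated)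
Conditions: MgCl2 (20 mol%), Et3N, TMSCl, EtOAc, rt; then citric acid, MeOH, 0 °C
Reagents that add atoms: none
Why: In this Evans magnesium-catalysed anti-aldol reaction, soft enolisation should give the magnesium-chelated Z-enolate, the benzyl group of the (S)-auxiliary blocks one enolate face (as in alkylations of such chelated enolates) and so sets the alkoxy-bearing carbon (future C3, R), the closed boat-like transition state places the new carbinol anti (future C2, R), and TMSCl silylates the aldolate to turn the magnesium over before the silyl ether is methanolysed.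

Step 8
Reactants: 19 the anti-aldol imide
Product: 20 (2R,3R)-3-[3-geranyl-2,4-bis(methoxymethoxy)phenyl]-3-hydroxy-N-methoxy-2-(methoxymethoxy)-N-methylpropanamide
Conditions: AlMe3, MeNHOMe·HCl, CH2Cl2, −10 → 0 °C; aq. potassium sodium tartrate
Reagents that add atoms: N,O-dimethylhydroxylamine hydrochloride, CNOC.Cl
Why: In this Weinreb transamination the aluminium amide, delivered through the aluminium alkoxide of the free β-hydroxyl, should attack the exocyclic imide carbonyl and release the auxiliary without touching either stereocentre.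

Step 9
Reactants: 20 the hydroxy Weinreb amide
Product: 21 (2R,3R)-3-[3-geranyl-2,4-bis(methoxymethoxy)phenyl]-N-methoxy-2-(methoxymethoxy)-N-methyl-3-[(triethylsilyl)oxy]propanamide
Conditions: TESCl, imidazole, DMF, 0 °C → rt
Reagents that add atoms: chlorotriethylsilane, CC[Si](Cl)(CC)CC
Why: Silyl ether formation at the secondary benzylic alcohol masks O1 as the latent nucleophile for the ring closure and removes the acidic proton before the organolithium step.

Step 10
Reactants: 13 5-fluoro-1,3-bis(methoxymethoxy)-2-prenylbenzene; 21 the TES-protected Weinreb amide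
Product: 24 (2R,3R)-1-[6-fluoro-2,4-bis(methoxymethoxy)-3-prenylphenyl]-3-[3-geranyl-2,4-bis(methoxymethoxy)phenyl]-2-(methoxymethoxy)-3-[(triethylsilyl)oxy]propan-1-one, via aryllithium 22 (not isolated), via lithium hemiaminal adduct 23 (not isolated)
Conditions: 13, s-BuLi, THF, −78 °C; then 21, −78 °C; AcOH, −78 °C
Reagents that add atoms: none
Why: Directed ortho-metalation at the ring carbon flanked by F and OMOM followed by Weinreb ketone synthesis should join ring A at C4, the chelated tetrahedral adduct preventing over-addition and the low temperature keeping the ortho-fluoroaryllithium from losing LiF.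

Step 11
Reactants: 24 the fluoro silyloxy ketone
Product: 26 (2R,3R)-2-[3-geranyl-2,4-bis(methoxymethoxy)phenyl]-3,5,7-tris(methoxymethoxy)-6-prenyl-2,3-dihydro-4H-chromen-4-one, via caesium alkoxide 25 (not isolated)
Conditions: CsF (20 mol%), 18-crown-6 (20 mol%), DMF, 0 °C → rt
Reagents that add atoms: none
Why: This is a fluoride-relay desilylative intramolecular nucleophilic aromatic substitution (addition–elimination): fluoride attacks silicon of the C2 silyl ether to free the alkoxide O1, which adds to C8a of ring A ipso to fluorine to give a Meisenheimer anion delocalised through C4a onto the C4 carbonyl oxygen, and loss of fluoride restores ring A and supplies the fluoride that unmasks the next molecule, so that Et3SiF is the only by-product. The closest known reaction types are the fluoride-catalysed etherification of acyl-activated fluoroarenes with silyl ethers and the alkoxide SNAr closure of 2-fluoroaryl β-hydroxy ketones to chroman-4-ones. Ring C closes in the 6-exo-trig mode, O1 and C8a being joined through C2–C3–C4–C4a. No stereocentre is created: C2 and C3 keep the aldol configuration because neither the C2–O1 nor the C3–O bond is broken, and the (2R,3R)-trans product is also the thermodynamically favoured diastereomer. The step needs O1 to attack faster than the unmasked β-alkoxy ketone undergoes retro-aldol cleavage or enolisation at C3, which the low standing concentration of alkoxide, the absence of stoichiometric base and the ortho-acyl activation of the C–F bond are meant to secure; attack by O3 is excluded by its MOM cap, and the 6-prenyl regiochemistry is fixed because only C8a carries a leaving group.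

Step 12
Reactants: 26 the penta-MOM flavanonol
Product: 28 (2R,3R)-2-(3-geranyl-2,4-dihydroxyphenyl)-3,5,7-trihydroxy-6-prenyl-2,3-dihydro-4H-chromen-4-one, via silylated pyridinium intermediate 27 (not isolated)
Conditions: TMSOTf, 2,2′-bipyridyl, CH2Cl2, 0 °C → rt; then H2O
Reagents that add atoms: none
Why: In this silyl triflate/bipyridyl acetal cleavage each MOM group is activated at its methoxy oxygen and its acetal carbon is taken by bipyridyl (the aryl oxygens leaving as silyl ethers), and water should then free all five hydroxyls under near-neutral conditions that spare the prenyl and geranyl alkenes and the acid- and base-sensitive flavanonol.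

**Compound list**

1 | resorcinol | Oc1cccc(O)c1 | starting material
2 | 1,3-bis(methoxymethoxy)benzene | COCOc1cccc(OCOC)c1 | intermediate
3 | geranyl bromide, (2E)-1-bromo-3,7-dimethylocta-2,6-diene | CC(C)=CCC/C(C)=C/CBr | starting material
4 | 2,6-bis(methoxymethoxy)phenyllithium (formed in situ) | [Li]c1c(OCOC)cccc1OCOC | intermediate
5 | 2-geranyl-1,3-bis(methoxymethoxy)benzene | CC(C)=CCC/C(C)=C/Cc1c(OCOC)cccc1OCOC | intermediate
6 | 3-geranyl-2,4-bis(methoxymethoxy)phenyllithium (formed in situ) | CC(C)=CCC/C(C)=C/Cc1c(OCOC)ccc([Li])c1OCOC | intermediate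
7 | lithium (dimethylamino)[3-geranyl-2,4-bis(methoxymethoxy)phenyl]methoxide (formed in situ) | CC(C)=CCC/C(C)=C/Cc1c(OCOC)ccc(C(O[Li])N(C)C)c1OCOC | intermediate
8 | 3-geranyl-2,4-bis(methoxymethoxy)benzaldehyde | CC(C)=CCC/C(C)=C/Cc1c(OCOC)ccc(C=O)c1OCOC | intermediate
9 | 5-fluororesorcinol (5-fluorobenzene-1,3-diol) | Oc1cc(O)cc(F)c1 | starting material
10 | 1-fluoro-3,5-bis(methoxymethoxy)benzene | COCOc1cc(F)cc(OCOC)c1 | intermediate
11 | prenyl bromide, 1-bromo-3-methylbut-2-ene | CC(C)=CCBr | starting material
12 | 4-fluoro-2,6-bis(methoxymethoxy)phenyllithium (formed in situ) | [Li]c1c(OCOC)cc(F)cc1OCOC | intermediate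
13 | 5-fluoro-1,3-bis(methoxymethoxy)-2-prenylbenzene | CC(C)=CCc1c(OCOC)cc(F)cc1OCOC | intermediate
14 | (4S)-4-benzyl-1,3-oxazolidin-2-one | O=C1OC[C@H](Cc2ccccc2)N1 | starting material
15 | (methoxymethoxy)acetic acid | COCOCC(=O)O | starting material
16 | (methoxymethoxy)acetic pivalic anhydride (formed in situ) | COCOCC(=O)OC(=O)C(C)(C)C | intermediate
17 | (4S)-4-benzyl-3-[(methoxymethoxy)acetyl]-1,3-oxazolidin-2-one | COCOCC(=O)N1[C@@H](Cc2ccccc2)COC1=O | intermediate
18 | trimethylsilyl ether of aldol imide 19 (formed in situ) | CC(C)=CCC/C(C)=C/Cc1c(OCOC)ccc([C@@H](O[Si](C)(C)C)[C@H](C(=O)N2[C@@H](Cc3ccccc3)COC2=O)OCOC)c1OCOC | intermediate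
19 | (4S)-4-benzyl-3-{(2R,3R)-3-[3-geranyl-2,4-bis(methoxymethoxy)phenyl]-3-hydroxy-2-(methoxymethoxy)propanoyl}-1,3-oxazolidin-2-one | CC(C)=CCC/C(C)=C/Cc1c(OCOC)ccc([C@@H](O)[C@H](C(=O)N2[C@@H](Cc3ccccc3)COC2=O)OCOC)c1OCOC | intermediate
20 | (2R,3R)-3-[3-geranyl-2,4-bis(methoxymethoxy)phenyl]-3-hydroxy-N-methoxy-2-(methoxymethoxy)-N-methylpropanamide | CC(C)=CCC/C(C)=C/Cc1c(OCOC)ccc([C@@H](O)[C@H](C(=O)N(C)OC)OCOC)c1OCOC | intermediate
21 | (2R,3R)-3-[3-geranyl-2,4-bis(methoxymethoxy)phenyl]-N-methoxy-2-(methoxymethoxy)-N-methyl-3-[(triethylsilyl)oxy]propanamide | CC(C)=CCC/C(C)=C/Cc1c(OCOC)ccc([C@@H](O[Si](CC)(CC)CC)[C@H](C(=O)N(C)OC)OCOC)c1OCOC | intermediate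
22 | 6-fluoro-2,4-bis(methoxymethoxy)-3-prenylphenyllithium (formed in situ) | CC(C)=CCc1c(OCOC)cc(F)c([Li])c1OCOC | intermediate
23 | lithium hemiaminal adduct of 22 with 21 (formed in situ; new carbinol centre undefined) | CC(C)=CCC/C(C)=C/Cc1c(OCOC)ccc([C@@H](O[Si](CC)(CC)CC)[C@H](C(O[Li])(N(C)OC)c2c(F)cc(OCOC)c(CC=C(C)C)c2OCOC)OCOC)c1OCOC | intermediate
24 | (2R,3R)-1-[6-fluoro-2,4-bis(methoxymethoxy)-3-prenylphenyl]-3-[3-geranyl-2,4-bis(methoxymethoxy)phenyl]-2-(methoxymethoxy)-3-[(triethylsilyl)oxy]propan-1-one | CC(C)=CCC/C(C)=C/Cc1c(OCOC)ccc([C@@H](O[Si](CC)(CC)CC)[C@H](C(=O)c2c(F)cc(OCOC)c(CC=C(C)C)c2OCOC)OCOC)c1OCOC | intermediate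
25 | caesium alkoxide of desilylated 24 (formed in situ) | CC(C)=CCC/C(C)=C/Cc1c(OCOC)ccc([C@@H]([O-])[C@H](C(=O)c2c(F)cc(OCOC)c(CC=C(C)C)c2OCOC)OCOC)c1OCOC.[Cs+] | intermediate
26 | (2R,3R)-2-[3-geranyl-2,4-bis(methoxymethoxy)phenyl]-3,5,7-tris(methoxymethoxy)-6-prenyl-2,3-dihydro-4H-chromen-4-one | CC(C)=CCC/C(C)=C/Cc1c(OCOC)ccc([C@H]2Oc3cc(OCOC)c(CC=C(C)C)c(OCOC)c3C(=O)[C@@H]2OCOC)c1OCOC | intermediate
27 | tetrakis(trimethylsilyl) aryl ether of 28 whose O3 carries a CH2 group bound to N of 2,2′-bipyridinium, triflate salt (formed in situ) | CC(C)=CCC/C(C)=C/Cc1c(O[Si](C)(C)C)ccc([C@H]2Oc3cc(O[Si](C)(C)C)c(CC=C(C)C)c(O[Si](C)(C)C)c3C(=O)[C@@H]2OC[n+]2ccccc2-c2ccccn2)c1O[Si](C)(C)C.[O-]S(=O)(=O)C(F)(F)F | intermediate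
28 | (2R,3R)-2-(3-geranyl-2,4-dihydroxyphenyl)-3,5,7-trihydroxy-6-prenyl-2,3-dihydro-4H-chromen-4-one | CC(C)=CCC/C(C)=C/Cc1c(O)ccc([C@H]2Oc3cc(O)c(CC=C(C)C)c(O)c3C(=O)[C@@H]2O)c1O | target

**Step count**

Total: 12 steps. Longest linear sequence: 9 steps (steps 1, 2, 3, 7, 8, 9, 10, 11, 12).

**Steps most likely to fail**

Step 11. The unmasked β-alkoxy ketone may fragment by retro-aldol cleavage or enolise at C3 faster than O1 closes onto C8a, which would erode the C2/C3 configuration or consume material. The fallback replaces addition–elimination by palladium-catalysed C–O coupling under a weak heterogeneous base. It sets out from 20. Purchased 5-chlororesorcinol is converted, as in steps 4 and 5, into 1-chloro-3,5-bis(methoxymethoxy)benzene F1 and then 5-chloro-1,3-bis(methoxymethoxy)-2-prenylbenzene F2. F2 is metalated between Cl and OMOM (n-BuLi, THF, −78 °C) to the aryllithium F3, which is added in excess to the hydroxy Weinreb amide 20 (AcOH quench) to give the chloro hydroxy ketone F4. Treatment of F4 with Pd(OAc)2, 2-(di-tert-butylphosphino)-1,1′-binaphthyl and Cs2CO3 in toluene at 70 °C should close ring C by oxidative addition of zerovalent palladium into the C8a–Cl bond, alkoxide binding and C–O reductive elimination. The fallback comes back to the route at 26.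

Step 7. Facial control or anti selectivity may be incomplete for the α-alkoxy magnesium enolate, and the aldol may revert with the electron-rich, ortho-substituted aldehyde. The fallback moves stereocontrol from the auxiliary to a chiral Lewis acid in an open-transition-state Mukaiyama aldol. It sets out from 15 and 8. Acid 15 is converted (EtSH, dicyclohexylcarbodiimide, 4-dimethylaminopyridine) into S-ethyl (methoxymethoxy)ethanethioate F5, which is enolised and silylated (LiN(i-Pr)2, TMSCl, THF, −78 °C) to the (Z)-silyl ketene thioacetal F6. Addition of F6 to aldehyde 8 mediated by Sn(OTf)2, a chiral 2-(aminomethyl)pyrrolidine diamine of the enantiomeric series that delivers the (2R,3R) adduct, and Bu2Sn(OAc)2 in propionitrile at −78 °C should give the anti thioester F7. Treatment of F7 with MeNHOMe·HCl and i-PrMgCl in THF at −20 °C comes back to the route at 20.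

Step 10. The ortho-fluoroaryllithium may lose LiF to an aryne before it adds to the hindered, α-branched Weinreb amide. The fallback replaces acyl substitution by addition to a more electrophilic aldehyde followed by oxidation. It sets out from 21, which is reduced with i-Bu2AlH (THF, −78 °C) to the aldehyde F8. Aryllithium 22 should add to F8 rapidly at −78 °C to give the carbinol F9 as a mixture of epimers at the new carbinol centre, which is of no consequence. Oxidation of F9 with Dess–Martin periodinane buffered with NaHCO3 in CH2Cl2 comes back to the route at 24.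

**Further compounds**

F1 | step 11 | 1-chloro-3,5-bis(methoxymethoxy)benzene | COCOc1cc(Cl)cc(OCOC)c1
F2 | step 11 | 5-chloro-1,3-bis(methoxymethoxy)-2-prenylbenzene | CC(C)=CCc1c(OCOC)cc(Cl)cc1OCOC
F3 | step 11 | 6-chloro-2,4-bis(methoxymethoxy)-3-prenylphenyllithium | CC(C)=CCc1c(OCOC)cc(Cl)c([Li])c1OCOC
F4 | step 11 | (2R,3R)-1-[6-chloro-2,4-bis(methoxymethoxy)-3-prenylphenyl]-3-[3-geranyl-2,4-bis(methoxymethoxy)phenyl]-3-hydroxy-2-(methoxymethoxy)propan-1-one | CC(C)=CCC/C(C)=C/Cc1c(OCOC)ccc([C@@H](O)[C@H](C(=O)c2c(Cl)cc(OCOC)c(CC=C(C)C)c2OCOC)OCOC)c1OCOC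
F5 | step 7 | S-ethyl (methoxymethoxy)ethanethioate | CCSC(=O)COCOC
F6 | step 7 | {[(Z)-1-(ethylsulfanyl)-2-(methoxymethoxy)ethenyl]oxy}trimethylsilane | CCS/C(=C\OCOC)O[Si](C)(C)C
F7 | step 7 | S-ethyl (2R,3R)-3-[3-geranyl-2,4-bis(methoxymethoxy)phenyl]-3-hydroxy-2-(methoxymethoxy)propanethioate | CC(C)=CCC/C(C)=C/Cc1c(OCOC)ccc([C@@H](O)[C@H](C(=O)SCC)OCOC)c1OCOC
F8 | step 10 | (2R,3R)-3-[3-geranyl-2,4-bis(methoxymethoxy)phenyl]-2-(methoxymethoxy)-3-[(triethylsilyl)oxy]propanal | CC(C)=CCC/C(C)=C/Cc1c(OCOC)ccc([C@@H](O[Si](CC)(CC)CC)[C@H](C=O)OCOC)c1OCOC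
F9 | step 10 | secondary alcohol from addition of 22 to F8 (chain configuration as in 21, both epimers at the new carbinol carbon) | CC(C)=CCC/C(C)=C/Cc1c(OCOC)ccc([C@@H](O[Si](CC)(CC)CC)[C@H](C(O)c2c(F)cc(OCOC)c(CC=C(C)C)c2OCOC)OCOC)c1OCOC
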